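**Plan**

- Retrosynthesis: the 3-O-acetyl group and three O-benzyl groups (5-O, 3'-O, 4'-O) are removed first; then the C2–C3 bond of the pyranone is cut.
- Enabling feature: C2 carries the ring oxygen O1 and the 3,4-dioxygenated aryl group (a latent oxocarbenium ion), and C3 carries an oxygen next to the C4 ketone (a latent enediolate).
- Joining O3 to C2 in place of C3 gives a seven-membered cyclic acetal, a 2-aryl-1,3-benzodioxepin-5-one (ring O1–C2–O3–C3–C4–C4a–C8a), in which the later 3-oxygen is a ring atom.
- Forward: acetophenone 1 is benzylated and oxidised to ketol 5; ketol 5 and aldehyde acetal 7 are joined through C–O bonds only to the racemic acetal 8.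
- A chiral Sc(III) catalyst then shifts C2 from O3 to C3: the seven-membered ring contracts to the pyranone, and C2–C3 and both stereocentres form at once; acetylation and hydrogenolysis finish the route.
- Stereochemistry: the acetal centre is erased on ionisation (stereoconvergent); C3 comes from the ligand-screened face of the chelated enediolate, and C2 follows through a half-chair closure (2,3-trans).

Key step: step 5

Remark: compounds 1 and 6 are taken as commercial; the sense of induction of the scandium–pybox catalyst in step 5 is set by the ligand enantiomer chosen and is checked in a test run.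

**Step 1**
Reactants: 1 1-(2,6-dihydroxy-4-methoxyphenyl)ethan-1-one
Product: 2 1-[2-(benzyloxy)-6-hydroxy-4-methoxyphenyl]ethan-1-one
Conditions: BnBr (1.05 equiv), K2CO3 (1.1 equiv), acetone, reflux
Reagents that add atoms: benzyl bromide BrCc1ccccc1
Why: Williamson ether synthesis; the two phenols are equivalent, and after the first alkylation the remaining hydroxyl is hydrogen-bonded to the ketone and far less nucleophilic, so one equivalent of benzyl bromide should stop at the mono-ether, and no stereocentre is formed.

**Step 2**
Reactants: 2 1-[2-(benzyloxy)-6-hydroxy-4-methoxyphenyl]ethan-1-one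
Product: 5 1-[2-(benzyloxy)-6-hydroxy-4-methoxyphenyl]-2-hydroxyethan-1-one, via bis(trimethylsilyl) enol ether 3 (not isolated), via bis-silylated hydroxy ketone 4 (not isolated)
Conditions: TMSOTf (2.4 equiv), Et3N (3 equiv), CH2Cl2, 0 °C; pentane trituration, concentrate; mCPBA (1.05 equiv), CH2Cl2, −20 → 0 °C; 1 M HCl, THF, rt
Reagents that add atoms: mCPBA O=C(OO)c1cccc(Cl)c1; trimethylsilyl triflate C[Si](C)(C)OS(=O)(=O)C(F)(F)F (silyl groups of 3 and 4 only)
Why: Rubottom oxidation; soft enolisation silylates the phenol and turns the methyl ketone into its silyl enol ether, whose double bond is epoxidised by the peracid faster than the arene, and silyl migration followed by acidic work-up should give the primary ketol without a stereocentre.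

**Step 3**
Reactants: 6 3,4-bis(benzyloxy)benzaldehyde
Product: 7 1,2-bis(benzyloxy)-4-(dimethoxymethyl)benzene
Conditions: HC(OMe)3 (1.5 equiv), p-TsOH·H2O (cat.), MeOH, rt; K2CO3 quench
Reagents that add atoms: trimethyl orthoformate COC(OC)OC
Why: Acid-catalysed acetalisation of an aromatic aldehyde with the orthoformate as methanol source and water scavenger; no stereocentre is formed.

**Step 4**
Reactants: 5 1-[2-(benzyloxy)-6-hydroxy-4-methoxyphenyl]-2-hydroxyethan-1-one; 7 1,2-bis(benzyloxy)-4-(dimethoxymethyl)benzene
Product: 8 rac-6-(benzyloxy)-2-[3,4-bis(benzyloxy)phenyl]-8-methoxy-2H-1,3-benzodioxepin-5(4H)-one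
Conditions: PPTS (10 mol %), PhMe, 5 Å MS, 40 °C; Et3N quench; Et3N-deactivated silica
Reagents that add atoms: none
Why: Transacetalisation; the acetal of the electron-rich aldehyde ionises under mild acid, the primary hydroxyl exchanges first and the ortho phenol then closes the seven-membered ring while the sieves take up methanol, and the acetal centre forms as a racemate that is erased in step 5.

**Step 5**
Reactants: 8 rac-6-(benzyloxy)-2-[3,4-bis(benzyloxy)phenyl]-8-methoxy-2H-1,3-benzodioxepin-5(4H)-one
Product: 9 (2R,3R)-5-(benzyloxy)-2-[3,4-bis(benzyloxy)phenyl]-3-hydroxy-7-methoxy-2,3-dihydro-4H-chromen-4-one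
Conditions: Sc(OTf)3 (10 mol %), Ph-pybox (12 mol %, the enantiomer that gives the 2R,3R configuration), 2,6-lutidine (20 mol %), 4 Å MS, CH2Cl2 (0.02 M), −40 → 0 °C
Reagents that add atoms: none
Why: Proposed new method: the oxophilic Sc(III) centre binds the only basic acetal oxygen of 8 (the later O3), the O3–C2 bond ionises to an E-configured aryloxy-benzylic oxocarbenium ion (O1=C2, stabilised by the 4-benzyloxyphenyl group) that stays tied through the A ring to a scandium-chelated α-oxido ketone, 2,6-lutidine removes a C3 proton to give the chelated cis-enediolate, and C3 attacks C2, so that C2 shifts from O3 to C3, O3 leaves the ring as the 3-hydroxyl and the seven-membered dioxepinone becomes the six-membered pyranone. The closest known reaction types are the Petasis–Ferrier and the catalytic asymmetric [1,3] O-to-C rearrangements of enol acetals and ethers, which run through a Lewis-acid-bound enolate and a cation, and the additions of chiral chelated metal enolates formed by soft enolisation to acetal-derived oxocarbenium ions; the [1,2] shift with enolisation after ionisation is the new element. The pyranone closes in the 6-(enolendo)-endo-trig mode through a half-chair. C3 is controlled by the pybox ligand, which screens one face of the planar scandium enediolate, and C2 is controlled by C3 through the half-chair, in which the E-oxocarbenium holds the aryl group pseudo-equatorial and the chelate holds O3 pseudo-equatorial, which should give the 2,3-trans (2R,3R) isomer. The acetal centre of 8 is erased on ionisation, so both enantiomers converge on one ion pair. The step needs C- over O-recombination and attack through C3 and not C4 of the enediolate: the first is secured because C–C bond formation is the only irreversible exit, the second by the unhindered CH terminus and by the aryl ketone that results in a six-membered ring.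

**Step 6**
Reactants: 9 (2R,3R)-5-(benzyloxy)-2-[3,4-bis(benzyloxy)phenyl]-3-hydroxy-7-methoxy-2,3-dihydro-4H-chromen-4-one
Product: 10 (2R,3R)-5-(benzyloxy)-2-[3,4-bis(benzyloxy)phenyl]-7-methoxy-4-oxo-3,4-dihydro-2H-chromen-3-yl acetate
Conditions: Ac2O (1.5 equiv), pyridine, DMAP (cat.), CH2Cl2, 0 °C → rt
Reagents that add atoms: acetic anhydride CC(=O)OC(C)=O
Why: Acylation of the secondary 3-hydroxyl under nucleophilic catalysis; all phenols are masked, the base is too weak to enolise C3 or open the pyranone, and both stereocentres are untouched.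

**Step 7**
Reactants: 10 (2R,3R)-5-(benzyloxy)-2-[3,4-bis(benzyloxy)phenyl]-7-methoxy-4-oxo-3,4-dihydro-2H-chromen-3-yl acetate
Product: 11 3-O-acetylpadmatin, (2R,3R)-2-(3,4-dihydroxyphenyl)-5-hydroxy-7-methoxy-4-oxo-3,4-dihydro-2H-chromen-3-yl acetate
Conditions: H2 (1 atm), 10 % Pd/C, EtOAc, rt
Reagents that add atoms: none
Why: Hydrogenolysis of three aryl benzyl ethers over palladium under neutral conditions, which should leave the aryl ketone, the acetate and the C2–O1 bond intact and does not touch C2 or C3.

**Compound list**

1 | 1-(2,6-dihydroxy-4-methoxyphenyl)ethan-1-one | COc1cc(O)c(C(C)=O)c(O)c1 | starting material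
2 | 1-[2-(benzyloxy)-6-hydroxy-4-methoxyphenyl]ethan-1-one | COc1cc(O)c(C(C)=O)c(OCc2ccccc2)c1 | intermediate
3 | {3-(benzyloxy)-5-methoxy-2-[1-(trimethylsilyloxy)ethenyl]phenoxy}trimethylsilane (bis(trimethylsilyl) enol ether) | COc1cc(O[Si](C)(C)C)c(C(=C)O[Si](C)(C)C)c(OCc2ccccc2)c1 | intermediate
4 | 1-[2-(benzyloxy)-4-methoxy-6-(trimethylsilyloxy)phenyl]-2-(trimethylsilyloxy)ethan-1-one | COc1cc(O[Si](C)(C)C)c(C(=O)CO[Si](C)(C)C)c(OCc2ccccc2)c1 | intermediate
5 | 1-[2-(benzyloxy)-6-hydroxy-4-methoxyphenyl]-2-hydroxyethan-1-one | COc1cc(O)c(C(=O)CO)c(OCc2ccccc2)c1 | intermediate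
6 | 3,4-bis(benzyloxy)benzaldehyde | O=Cc1ccc(OCc2ccccc2)c(OCc2ccccc2)c1 | starting material
7 | 1,2-bis(benzyloxy)-4-(dimethoxymethyl)benzene | COC(OC)c1ccc(OCc2ccccc2)c(OCc2ccccc2)c1 | intermediate
8 | rac-6-(benzyloxy)-2-[3,4-bis(benzyloxy)phenyl]-8-methoxy-2H-1,3-benzodioxepin-5(4H)-one (racemic at the acetal carbon) | COc1cc(OCc2ccccc2)c2c(c1)OC(c1ccc(OCc3ccccc3)c(OCc3ccccc3)c1)OCC2=O | intermediate
9 | (2R,3R)-5-(benzyloxy)-2-[3,4-bis(benzyloxy)phenyl]-3-hydroxy-7-methoxy-2,3-dihydro-4H-chromen-4-one | COc1cc(OCc2ccccc2)c2c(c1)O[C@H](c1ccc(OCc3ccccc3)c(OCc3ccccc3)c1)[C@@H](O)C2=O | intermediate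
10 | (2R,3R)-5-(benzyloxy)-2-[3,4-bis(benzyloxy)phenyl]-7-methoxy-4-oxo-3,4-dihydro-2H-chromen-3-yl acetate | COc1cc(OCc2ccccc2)c2c(c1)O[C@H](c1ccc(OCc3ccccc3)c(OCc3ccccc3)c1)[C@@H](OC(C)=O)C2=O | intermediate
11 | 3-O-acetylpadmatin, (2R,3R)-2-(3,4-dihydroxyphenyl)-5-hydroxy-7-methoxy-4-oxo-3,4-dihydro-2H-chromen-3-yl acetate | COc1cc(O)c2c(c1)O[C@H](c1ccc(O)c(O)c1)[C@@H](OC(C)=O)C2=O | target

**Step count**

Total steps: 7. Longest linear sequence: 6 steps (steps 1, 2, 4, 5, 6, 7); step 3 is a one-step side branch.

**Steps most likely to fail**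

Step 5 (bears the label). The catalyst may discriminate the enediolate faces poorly. Enolisation of the intact ring before ionisation would give the enediol with the oxygens trans and hence closure to the 2,3-cis isomer. The cation may also be captured by the electron-rich A ring of a second molecule, or hydrolysed by traces of water. The fallback uses known chemistry, sets out from 2 (with aldehyde 6) and comes back at 9. The free phenol of 2 is protected with MOMCl and iPr2NEt to give 1-[2-(benzyloxy)-4-methoxy-6-(methoxymethoxy)phenyl]ethan-1-one F1. Claisen–Schmidt condensation of this ketone with 6 (KOH, EtOH) gives (E)-1-[2-(benzyloxy)-4-methoxy-6-(methoxymethoxy)phenyl]-3-[3,4-bis(benzyloxy)phenyl]prop-2-en-1-one F2. Juliá–Colonna epoxidation (poly-L-leucine, urea–H2O2, DBU, THF) should give [2-(benzyloxy)-4-methoxy-6-(methoxymethoxy)phenyl][(2R,3S)-3-[3,4-bis(benzyloxy)phenyl]oxiran-2-yl]methanone F3. Treatment with HCl in MeOH–THF removes the MOM group, and the freed phenol opens the epoxide at the benzylic carbon with inversion (6-endo) to give 9. The carbinol centre of the epoxide becomes C3 unchanged.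

Step 4. The equilibrium for bringing the ketone-bound phenol into a seven-membered mixed acetal may lie on the side of open or oligomeric acetals, and the product may hydrolyse or rearrange without stereocontrol on acidic supports. The fallback sets out from 5 (with aldehyde 6 in place of 7) and comes back at 8. Diol 5 is silylated again (TMSCl, Et3N, CH2Cl2) to its bis(trimethylsilyl) ether, which is compound 4 of the list. This ether is condensed with 6 under TMSOTf catalysis at −78 °C (Noyori acetalisation). The irreversible silyl transfer to hexamethyldisiloxane drives ring closure kinetically instead of through an acetal exchange equilibrium.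

Step 2. The peracid may attack the trioxygenated ring or bring about Baeyer–Villiger cleavage of the aryl ketone, and silylation of the hindered, hydrogen-bonded ketone may stay incomplete. The fallback replaces enol ether oxidation by halogenation and substitution, sets out from 2 and comes back at 5. Acetylation (Ac2O, pyridine) gives 2-acetyl-3-(benzyloxy)-5-methoxyphenyl acetate F4. α-Bromination with CuBr2 in EtOAc–CHCl3 at reflux gives 3-(benzyloxy)-2-(bromoacetyl)-5-methoxyphenyl acetate F5. Displacement with sodium formate in DMF gives 2-[2-(acetyloxy)-6-(benzyloxy)-4-methoxyphenyl]-2-oxoethyl formate F6. Acid-catalysed methanolysis (HCl, MeOH) of both esters gives 5; the phenol stays masked until the bromide is gone, so closure to a benzofuranone is avoided.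

**Further compounds**

F1 | step 5 | 1-[2-(benzyloxy)-4-methoxy-6-(methoxymethoxy)phenyl]ethan-1-one | COCOc1cc(OC)cc(OCc2ccccc2)c1C(C)=O
F2 | step 5 | (E)-1-[2-(benzyloxy)-4-methoxy-6-(methoxymethoxy)phenyl]-3-[3,4-bis(benzyloxy)phenyl]prop-2-en-1-one | COCOc1cc(OC)cc(OCc2ccccc2)c1C(=O)/C=C/c1ccc(OCc2ccccc2)c(OCc2ccccc2)c1
F3 | step 5 | [2-(benzyloxy)-4-methoxy-6-(methoxymethoxy)phenyl][(2R,3S)-3-[3,4-bis(benzyloxy)phenyl]oxiran-2-yl]methanone | COCOc1cc(OC)cc(OCc2ccccc2)c1C(=O)[C@@H]1O[C@H]1c1ccc(OCc2ccccc2)c(OCc2ccccc2)c1
F0 | step 4 | none | none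
F4 | step 2 | 2-acetyl-3-(benzyloxy)-5-methoxyphenyl acetate | CC(=O)Oc1cc(OC)cc(OCc2ccccc2)c1C(C)=O
F5 | step 2 | 3-(benzyloxy)-2-(bromoacetyl)-5-methoxyphenyl acetate | CC(=O)Oc1cc(OC)cc(OCc2ccccc2)c1C(=O)CBr
F6 | step 2 | 2-[2-(acetyloxy)-6-(benzyloxy)-4-methoxyphenyl]-2-oxoethyl formate | CC(=O)Oc1cc(OC)cc(OCc2ccccc2)c1C(=O)COC=O
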